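**Plan**

Cuts (drimane numbering): first the C11–O aryl ether, then C8=C12 (back to an 8-ketone), then C7–C8 and C8–C9 together, which removes C8 as carbon monoxide.
Enabling feature: in ring B (C5–C6=C7–C8–C9–C10) the methylene-bearing C8 is a single carbon wedged between C7 and the C9 stereocentre. Without it, the rest of ring B is a vinyl group (C6=C7) on C5 of a C5–C9–C10 cyclopropane fused to ring A.
Forward order: ring A is bought, the cyclopropane is fused on by adding a tethered diazoacetate to C5=C10, ring B arises by [5+1] carbonylation, and the coumarin is attached last.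
Stereochemistry: a chiral dirhodium carboxamidate sets the absolute sense at C5, C9 and C10. The lactone tether forces C11 cis to the 10-methyl, and C9 and C10 pass through the ring expansion unchanged.
5α-H is set when the 5-en-8-one is conjugated by base to the trans-fused 6-en-8-one, which also places C6=C7. The axial 3α-OH comes from LiBH(s-Bu)3 reduction of the 3-ketone.

Key step: step 13

Numbering: drimane locants are used for all route carbons (ring A = C1–C2–C3–C4–C5–C10; C6 = carbon on C5; C9 = former carbene carbon; C11 = carbon on C9; β = face of the 10-methyl).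
Assumption: the chiral catalyst is used as the enantiomer that attacks the alkene face leading to the series drawn; both enantiomers are equally accessible.

**Route**

Step 1
Reactants: 1 2,2-dimethylcyclohexane-1,3-dione; 2 ethylene glycol
Product: 3 6,6-dimethyl-1,4-dioxaspiro[4.5]decan-7-one
Conditions: 2 (1.0 equiv), p-TsOH·H2O (cat.), toluene, reflux, Dean–Stark trap
Reagents that add atoms: none
Why: Acid-catalysed ketalisation with one equivalent of diol and azeotropic water removal should stop at the monoketal, because the remaining carbonyl is then flanked by a quaternary carbon that carries a ketal.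

Step 2
Reactants: 3 6,6-dimethyl-1,4-dioxaspiro[4.5]decan-7-one
Product: 5 (±)-6,6,8-trimethyl-1,4-dioxaspiro[4.5]decan-7-one, via lithium enolate 4 (not isolated)
Conditions: LiN(i-Pr)2, THF, −78 °C; MeI, −78 → 0 °C
Reagents that add atoms: iodomethane, CI
Why: Kinetic enolate alkylation; only C10 carries enolisable hydrogens because C4 is quaternary, and the new stereocentre is irrelevant since step 3 erases it.

Step 3
Reactants: 5 (±)-6,6,8-trimethyl-1,4-dioxaspiro[4.5]decan-7-one
Product: 7 6,6,8-trimethyl-1,4-dioxaspiro[4.5]dec-7-en-7-yl trifluoromethanesulfonate, via lithium enolate 6 (not isolated)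
Conditions: LiN(i-Pr)2, THF, −78 → 0 °C; PhNTf2, 0 °C → rt
Reagents that add atoms: N-phenylbis(trifluoromethanesulfonimide), O=S(=O)(N(c1ccccc1)S(=O)(=O)C(F)(F)F)C(F)(F)F
Why: Enolate O-triflation; a single (tetrasubstituted C5=C10) enolate is possible, as is well known for 2,2,6-trimethylcyclohexanone.

Step 4
Reactants: 7 6,6,8-trimethyl-1,4-dioxaspiro[4.5]dec-7-en-7-yl trifluoromethanesulfonate; 8 carbon monoxide
Product: 9 methyl 6,6,8-trimethyl-1,4-dioxaspiro[4.5]dec-7-ene-7-carboxylate
Conditions: Pd(OAc)2 (5 mol %), PPh3 (10 mol %), CO (1 atm), Et3N, MeOH/DMF, 60 °C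
Reagents that add atoms: methanol, CO
Why: Palladium-catalysed alkoxycarbonylation of an enol triflate (oxidative addition to zerovalent palladium, CO insertion, methanolysis) installs C6 on C5 and is established for hindered 2,6,6-trimethylcyclohexenyl triflates.

Step 5
Reactants: 9 methyl 6,6,8-trimethyl-1,4-dioxaspiro[4.5]dec-7-ene-7-carboxylate
Product: 10 (6,6,8-trimethyl-1,4-dioxaspiro[4.5]dec-7-en-7-yl)methanol
Conditions: i-Bu2AlH (2.5 equiv), CH2Cl2, −78 → 0 °C; aq. KNa tartrate
Reagents that add atoms: none
Why: 1,2-Reduction of the enoate with an aluminium hydride gives the allylic alcohol, and at low temperature the dioxolane is not opened.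

Step 6
Reactants: 10 (6,6,8-trimethyl-1,4-dioxaspiro[4.5]dec-7-en-7-yl)methanol; 11 bromoacetyl bromide
Product: 12 (6,6,8-trimethyl-1,4-dioxaspiro[4.5]dec-7-en-7-yl)methyl bromoacetate
Conditions: NaHCO3, MeCN, 0 °C
Reagents that add atoms: none
Why: O-Acylation by the acyl bromide is fast even at a neopentyl-like primary alcohol, and the solid bicarbonate scavenges HBr so that the ketal survives.

Step 7
Reactants: 12 (6,6,8-trimethyl-1,4-dioxaspiro[4.5]dec-7-en-7-yl)methyl bromoacetate
Product: 13 (6,6,8-trimethyl-1,4-dioxaspiro[4.5]dec-7-en-7-yl)methyl diazoacetate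
Conditions: TsNHNHTs, DBU, THF, 0 °C
Reagents that add atoms: N,N'-ditosylhydrazine, Cc1ccc(cc1)S(=O)(=O)NNS(=O)(=O)c1ccc(C)cc1
Why: Diazoacetate synthesis from a bromoacetate; the hydrazide anion displaces bromide and two base-induced sulfinate eliminations unveil the diazo group under conditions harmless to ketal and alkene.

Step 8
Reactants: 13 (6,6,8-trimethyl-1,4-dioxaspiro[4.5]dec-7-en-7-yl)methyl diazoacetate
Product: 14 tricyclic cyclopropane lactone (C5–C9–C10 ring; C11(=O)–O–C6 bridge; 10-Me/C6/C11 all cis)
Conditions: Rh2(MPPIM)4 (1 mol %, enantiomer chosen to give 14; MPPIM = methyl 1-(3-phenylpropanoyl)-2-oxoimidazolidine-4-carboxylate), CH2Cl2, reflux, slow addition of 13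
Reagents that add atoms: none
Why: Enantioselective intramolecular metal-carbene cyclopropanation of an allylic diazoacetate: concerted syn addition keeps C1 and C4 cis, the five-membered lactone can only form with C11 cis to C6 and hence cis to the 10-methyl, the chiral carboxamidate ligands choose the alkene face and so fix C5, C9 and C10 together, and this imidazolidinone catalyst is the member of its family that keeps enantiocontrol when the internal alkene carbon is substituted, while no C–H bond is placed for γ-lactone insertion.

Step 9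
Reactants: 14 tricyclic cyclopropane lactone
Product: 15 cyclopropane 6,11-diol (5β-CH2OH; 9-CH2OH cis to it; 10β-Me)
Conditions: LiAlH4, THF, 0 °C → rt
Reagents that add atoms: none
Why: Hydride reduction of the lactone to the diol leaves ketal and cyclopropane untouched, and the diol offers a point where enantiomeric purity could be raised by recrystallisation.

Step 10
Reactants: 15 cyclopropane 6,11-diol
Product: 16 11-O-tert-butyldiphenylsilyl ether of 15 (free 6-OH)
Conditions: TBDPSCl (1.0 equiv), imidazole, CH2Cl2, −20 → 0 °C
Reagents that add atoms: tert-butyl(chloro)diphenylsilane, CC(C)(C)[Si](Cl)(c1ccccc1)c1ccccc1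
Why: Sterically governed monosilylation; the C11 hydroxyl hangs on a CH carbon, whereas the C6 hydroxyl is neopentyl on quaternary C5 between quaternary C4 and C10, so the bulky silyl chloride should take C11.

Step 11
Reactants: 16 11-O-TBDPS 6-alcohol
Product: 17 cyclopropanecarbaldehyde (C6 = CHO on C5; 11-OTBDPS)
Conditions: n-Pr4N[RuO4] (5 mol %), NMO, 4 Å MS, CH2Cl2, rt
Reagents that add atoms: none
Why: Ley–Griffith oxidation converts the hindered primary alcohol into a non-enolisable aldehyde under neutral conditions tolerated by the ketal and silyl ether.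

Step 12
Reactants: 17 cyclopropanecarbaldehyde
Product: 18 ring A fused vinylcyclopropane (5β-vinyl; 10β-Me; C9 bridging the α face; 9-CH2OTBDPS cis to vinyl; 3,3-ethylenedioxy)
Conditions: Ph3PCH3Br, KOt-Bu, THF, 0 °C → rt
Reagents that add atoms: methyltriphenylphosphonium bromide, C[P+](c1ccccc1)(c1ccccc1)c1ccccc1.[Br-]
Why: Wittig methylenation with the small unstabilised ylide works on hindered aldehydes, and with no α-hydrogen on C5 nothing can epimerise.

Step 13
Reactants: 18 ring A fused vinylcyclopropane; 8 carbon monoxide
Product: 19 3,3-ethylenedioxy-11-(tert-butyldiphenylsilyloxy)-12-nordrim-5-en-8-one (9α-H; 10β-Me)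
Conditions: [Rh(CO)2Cl]2 (5 mol %), dppp (11 mol %), AgOTf (12 mol %), CO (0.2 atm in N2), 4 Å MS, 1,2-dichloroethane, 85 °C
Reagents that add atoms: none
Why: The cationic monovalent rhodium centre binds the vinyl group and adds oxidatively into the adjacent strained C5–C9 bond to give a rhodacyclohexene that is π-allyl over C5–C6–C7 and σ-bound at C9; CO migrates into the C9–Rh bond and reductive elimination joins the acyl carbon (C8) to the allyl terminus C7. The closest known reaction type is this one itself, the rhodium-catalysed [5+1] carbonylative ring expansion of vinylcyclopropanes to cyclohex-3-enones, whose iron- and cobalt-carbonyl versions also cover ring-fused alkenylcyclopropanes. Ring B closes as a six-membered carbocycle by C7–C8 reductive elimination from the seven-membered acylrhodacycle, a formal [5+1] cycloaddition of the C7–C6–C5–C10–C9 unit with CO. No stereocentre is created: C5 turns sp2, C10 is not touched, and C9 keeps its configuration because C–C insertion and acyl migration both go with retention, so the cis C11/10-methyl pair of 18 becomes the 9β,10β pair of 19. The selectivity needed is cleavage of C5–C9 and not of the ring-fusion bond C5–C10; it is secured because C9 is a CH carbon giving a secondary alkyl–rhodium bond while C10 is quaternary, and because opening C5–C10 would lead to a bridged bicyclo[4.3.1] enone with a bridgehead alkene. The C4 gem-dimethyl group pushes the vinyl terminus toward C9, the rotamer that gives the cis ring alkene, and the low CO pressure leaves the metal able to insert yet saturated enough to hold back β-hydride loss from C11.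

Step 14
Reactants: 19 12-nordrim-5-en-8-one
Product: 20 3,3-ethylenedioxy-11-(tert-butyldiphenylsilyloxy)-12-nordrim-6-en-8-one (5α-H; 9α-H; 10β-Me)
Conditions: DBU (0.3 equiv), CH2Cl2, rt
Reagents that add atoms: none
Why: Base-mediated conjugation of a β,γ-enone through the extended dienolate; C5 is protonated from the α face, away from the axial 10β- and 4β-methyls, the equilibrium favours the trans-fused conjugated enone, and the equatorial 9β side chain is also the thermodynamic arrangement at the epimerisable C9.

Step 15
Reactants: 20 12-nordrim-6-en-8-one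
Product: 21 3,3-ethylenedioxy-11-(tert-butyldiphenylsilyloxy)drima-6,8(12)-diene
Conditions: Cp2TiMe2 (2.5 equiv), toluene, 70 °C, dark
Reagents that add atoms: dimethyltitanocene, C[Ti+2]C.[cH-]1cccc1.[cH-]1cccc1
Why: Petasis methylenation; the non-basic titanium methylidene converts the enone carbonyl into C8=C12 without enolising C9, so neither epimerisation nor β-elimination of the silyloxy group is expected.

Step 16
Reactants: 21 3,3-ethylenedioxy diene
Product: 22 11-(tert-butyldiphenylsilyloxy)drima-6,8(12)-dien-3-one
Conditions: PPTS (0.2 equiv), acetone/H2O (10:1), 50 °C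
Reagents that add atoms: water, O
Why: Mild acid-catalysed ketal hydrolysis; ionisation is helped by relief of strain next to C4, the weak pyridinium acid should not protonate the transoid diene, and the diphenyl-substituted silyl ether is stable to it.

Step 17
Reactants: 22 drima-6,8(12)-dien-3-one
Product: 23 11-(tert-butyldiphenylsilyloxy)drima-6,8(12)-dien-3α-ol
Conditions: LiBH(s-Bu)3, THF, −78 → 0 °C; then H2O
Reagents that add atoms: none
Why: Bulky trialkylborohydride reduction; the reagent avoids the axial hydrogens at C1 and C5 and attacks the chair 4,4-dimethyl-3-ketone along the equatorial trajectory, giving the axial 3α-alcohol as is usual for such ketones.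

Step 18
Reactants: 23 silyl ether 3α-ol
Product: 24 drima-6,8(12)-diene-3α,11-diol
Conditions: n-Bu4NF, THF, rt
Reagents that add atoms: none
Why: Fluoride-induced desilylation frees the primary C11 alcohol without acid, so the diene is not at risk.

Step 19
Reactants: 24 drima-6,8(12)-diene-3α,11-diol; 25 umbelliferone
Product: 26 7-[(3α-hydroxydrima-6,8(12)-dien-11-yl)oxy]coumarin (target)
Conditions: PPh3, DIAD, THF, 0 °C → rt
Reagents that add atoms: none
Why: Mitsunobu etherification; only the primary C11 hydroxyl is activated, because the axial 3α-hydroxyl next to quaternary C4 is too hindered, the acidic phenol is a good partner, and no stereocentre is involved.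

**Compound list**

1 | 2,2-dimethylcyclohexane-1,3-dione | CC1(C)C(=O)CCCC1=O | starting material
2 | ethylene glycol | OCCO | starting material
3 | 6,6-dimethyl-1,4-dioxaspiro[4.5]decan-7-one | CC1(C)C(=O)CCCC12OCCO2 | intermediate
4 | lithium enolate of 3 (C5=C10) | [Li]OC1=CCCC2(OCCO2)C1(C)C | intermediate
5 | (±)-6,6,8-trimethyl-1,4-dioxaspiro[4.5]decan-7-one | CC1CCC2(OCCO2)C(C)(C)C1=O | intermediate
6 | lithium enolate of 5 (tetrasubstituted C5=C10) | [Li]OC1=C(C)CCC2(OCCO2)C1(C)C | intermediate
7 | 6,6,8-trimethyl-1,4-dioxaspiro[4.5]dec-7-en-7-yl trifluoromethanesulfonate | CC1=C(OS(=O)(=O)C(F)(F)F)C(C)(C)C2(OCCO2)CC1 | intermediate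
8 | carbon monoxide | [C-]#[O+] | starting material
9 | methyl 6,6,8-trimethyl-1,4-dioxaspiro[4.5]dec-7-ene-7-carboxylate | COC(=O)C1=C(C)CCC2(OCCO2)C1(C)C | intermediate
10 | (6,6,8-trimethyl-1,4-dioxaspiro[4.5]dec-7-en-7-yl)methanol | OCC1=C(C)CCC2(OCCO2)C1(C)C | intermediate
11 | bromoacetyl bromide | O=C(Br)CBr | starting material
12 | (6,6,8-trimethyl-1,4-dioxaspiro[4.5]dec-7-en-7-yl)methyl bromoacetate | O=C(CBr)OCC1=C(C)CCC2(OCCO2)C1(C)C | intermediate
13 | (6,6,8-trimethyl-1,4-dioxaspiro[4.5]dec-7-en-7-yl)methyl diazoacetate | [N-]=[N+]=CC(=O)OCC1=C(C)CCC2(OCCO2)C1(C)C | intermediate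
14 | cyclopropane γ-lactone: ring A (3,3-ethylenedioxy, 4,4,10-trimethyl) fused at C5–C10 to a cyclopropane completed by C9; lactone C9–C11(=O)–O–C6H2–C5; C6, C11 and 10-Me on one cyclopropane face, C1, C4 and H9 on the other | O=C1OC[C@@]23C(C)(C)C4(OCCO4)CC[C@]2(C)[C@@H]13 | intermediate
15 | cyclopropane 6,11-diol (5β-CH2OH, 9-CH2OH cis to it and to 10β-Me, 3,3-ethylenedioxy) | OC[C@@]12C(C)(C)C3(OCCO3)CC[C@]1(C)[C@H]2CO | intermediate
16 | 11-O-TBDPS ether of 15, free 6-OH | OC[C@@]12C(C)(C)C3(OCCO3)CC[C@]1(C)[C@H]2CO[Si](c1ccccc1)(c1ccccc1)C(C)(C)C | intermediate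
17 | C5 carbaldehyde (C6 = CHO), 11-OTBDPS, same cyclopropane configuration | O=C[C@@]12C(C)(C)C3(OCCO3)CC[C@]1(C)[C@H]2CO[Si](c1ccccc1)(c1ccccc1)C(C)(C)C | intermediate
18 | ring A fused vinylcyclopropane: 5β-vinyl, 10β-Me, C9 bridging the α face, 9-CH2OTBDPS cis to vinyl and methyl, 3,3-ethylenedioxy | C=C[C@@]12C(C)(C)C3(OCCO3)CC[C@]1(C)[C@H]2CO[Si](c1ccccc1)(c1ccccc1)C(C)(C)C | intermediate
19 | 3,3-ethylenedioxy-11-(TBDPS-oxy)-12-nordrim-5-en-8-one (9α-H, 10β-Me) | O=C1CC=C2C(C)(C)C3(OCCO3)CC[C@]2(C)[C@H]1CO[Si](c1ccccc1)(c1ccccc1)C(C)(C)C | intermediate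
20 | 3,3-ethylenedioxy-11-(TBDPS-oxy)-12-nordrim-6-en-8-one (5α-H, 9α-H, 10β-Me) | O=C1C=C[C@H]2C(C)(C)C3(OCCO3)CC[C@]2(C)[C@H]1CO[Si](c1ccccc1)(c1ccccc1)C(C)(C)C | intermediate
21 | 3,3-ethylenedioxy-11-(TBDPS-oxy)drima-6,8(12)-diene | C=C1C=C[C@H]2C(C)(C)C3(OCCO3)CC[C@]2(C)[C@H]1CO[Si](c1ccccc1)(c1ccccc1)C(C)(C)C | intermediate
22 | 11-(TBDPS-oxy)drima-6,8(12)-dien-3-one | C=C1C=C[C@H]2C(C)(C)C(=O)CC[C@]2(C)[C@H]1CO[Si](c1ccccc1)(c1ccccc1)C(C)(C)C | intermediate
23 | 11-(TBDPS-oxy)drima-6,8(12)-dien-3α-ol | C=C1C=C[C@H]2C(C)(C)[C@H](O)CC[C@]2(C)[C@H]1CO[Si](c1ccccc1)(c1ccccc1)C(C)(C)C | intermediate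
24 | drima-6,8(12)-diene-3α,11-diol | C=C1C=C[C@H]2C(C)(C)[C@H](O)CC[C@]2(C)[C@H]1CO | intermediate
25 | umbelliferone (7-hydroxycoumarin) | O=c1ccc2ccc(O)cc2o1 | starting material
26 | 7-{[(3R,5R,9S,10S)-3-hydroxydrima-6,8(12)-dien-11-yl]oxy}-2H-chromen-2-one (3α-OH, 5α-H, 9α-H, 10β-Me) | C=C1C=C[C@H]2C(C)(C)[C@H](O)CC[C@]2(C)[C@H]1COc1ccc2ccc(=O)oc2c1 | target

**Totals and risks**

Total step count: 19. Longest linear sequence: 19 steps (from 1).

Steps most likely to fail:

Step 13. Oxidative addition next to the fully substituted C5 may be too slow. Alternatively, the rhodacycle may drain away through β-hydride loss from C11 and end in ring-opened dienes. The fallback sets out from 18 and comes back at 19. The carbonyl is delivered by a stoichiometric, light-driven iron carbonyl insertion instead of a catalytic C–C oxidative addition. Irradiation of 18 with Fe(CO)5 in 2-propanol under CO first binds a zerovalent Fe(CO)4 fragment to the vinyl group. Ring opening of C5–C9 then gives an acyl(π-allyl)iron tricarbonyl. This species is coordinatively saturated, so it offers no free site for β-hydride loss, and it collapses under CO to 19. No compound outside the list is made.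

Step 8. Carbene transfer to a tetrasubstituted alkene beside quaternary C4 may be slow enough for carbene dimerisation to compete, and discrimination between the two alkene faces may be poor. The fallback sets out from 13 and comes back at 15; absolute configuration is obtained by resolution instead of catalysis. Achiral Rh2(OAc)4 in CH2Cl2 turns 13 into the racemic lactone F1, whose relative configuration is still dictated by the tether. LiAlH4 then gives the racemic diol F2. Acylation of its less hindered C11 hydroxyl with (S)-2-methoxy-2-phenylacetic acid (EDC·HCl, DMAP, CH2Cl2) gives two diastereomeric monoesters, which are separated by chromatography or crystallisation. The diastereomer of the drimane series, the (S)-O-methylmandelate monoester F3, is saponified (LiOH, THF/H2O) to 15.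

Step 14. Protonation of the extended dienolate at C5 may lack facial bias, or the equilibrium may stop short of full conjugation. Enolisation toward C9 may also trigger E1cB loss of the silanolate from C11. The fallback sets out from 19 and comes back at 20; C5 is set by a base-free radical hydrogenation and the alkene is reintroduced afterwards. Mn(dpm)3 (cat.), PhSiH3 and t-BuOOH in i-PrOH add a hydrogen atom to C6 and then to the tertiary C5 radical, in the sense that gives the more stable trans-decalin, the saturated 8-ketone F4. Kinetic enolisation at the C7 methylene (LiN(i-Pr)2, TMSCl, THF, −78 °C) gives the Δ7 trimethylsilyl enol ether F5. Saegusa–Ito oxidation with Pd(OAc)2 in MeCN then gives 20.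

**Further compounds**

F0 | step 13 | none | none
F1 | step 8 | (±)-cyclopropane γ-lactone, relative configuration as in 14 | O=C1OCC23C(C)(C)C4(OCCO4)CCC2(C)C13
F2 | step 8 | (±)-cyclopropane 6,11-diol, relative configuration as in 15 | OCC12C(C)(C)C3(OCCO3)CCC1(C)C2CO
F3 | step 8 | 11-O-[(S)-2-methoxy-2-phenylacetyl] monoester of 15 | OC[C@@]12C(C)(C)C3(OCCO3)CC[C@]1(C)[C@H]2COC(=O)[C@@H](OC)c1ccccc1
F4 | step 14 | 3,3-ethylenedioxy-11-(TBDPS-oxy)-12-nordriman-8-one (5α-H, 9α-H, 10β-Me) | O=C1CC[C@H]2C(C)(C)C3(OCCO3)CC[C@]2(C)[C@H]1CO[Si](c1ccccc1)(c1ccccc1)C(C)(C)C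
F5 | step 14 | 8-(trimethylsilyloxy)-3,3-ethylenedioxy-11-(TBDPS-oxy)-12-nordrim-7-ene | C[Si](C)(C)OC1=CC[C@H]2C(C)(C)C3(OCCO3)CC[C@]2(C)[C@H]1CO[Si](c1ccccc1)(c1ccccc1)C(C)(C)C
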